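**Retrosynthetic overview**

1. Both C6–O ester bonds are made last by a double Mitsunobu esterification (inversion at C6) of (2E,6E)-2,6-dimethylocta-2,6-dienedioic acid (four steps from geranyl acetate) with two molecules of the 6R amino alcohol 6-epi-incarvilline.
2. The amino alcohol comes from an N-Boc cis-fused bicyclic ketone (LiAlH4 turns Boc into N-methyl); C4a and the cis ring fusion come from hydrogenation of a C4a=C5 cyclopentenone.
3. Key disconnection: the cyclopentenone is cut at C6–C7 and C5–C4a into an α-ethylidene piperidin-4-one (C7=C7a–C4a=O, three carbons) and acetaldehyde (C5–C6, two carbons), joined by a domino Stetter addition/aldol condensation.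
4. Enabling feature: in the cyclopentane ring (C4a–C5–C6–C7–C7a) the oxygen-bearing C6 and the ring-fusion carbon C4a are 1,4-related, so the carbocycle is a latent 1,4-diketone. Its second carbonyl (C4a) is the ring ketone of a piperidin-4-one, and the methyl-bearing C7 is the β-carbon of that ketone's exocyclic enone.
5. Ring order: piperidine ring bought, cyclopentane ring closed in the key step. Relative configuration comes from thermodynamic control (C4, C7a, C7), hydrogenation (C4a) and hydride reduction (C6); absolute configuration comes from a lipase kinetic resolution.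

Key step: step 3

Numbering: bicyclic compounds use cyclopenta[c]pyridine locants (C1, N2, C3, C4, C4a, C5, C6, C7, C7a).

Remark: commercial 1 is racemic and its stereocenter is labile (α to the ketone), so 3–9 are racemates (SMILES and descriptors show the enantiomer that is carried on) and the absolute configuration is introduced in step 6.

**Route**

Step 1
Reactants: 1 tert-butyl 3-methyl-4-oxopiperidine-1-carboxylate; 2 acetaldehyde
Product: 3 tert-butyl 3-(1-hydroxyethyl)-5-methyl-4-oxopiperidine-1-carboxylate
Conditions: LiN(i-Pr)2 (1.1 equiv), THF, −78 °C; 2 (1.5 equiv), −78 °C; aq NH4Cl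
Reagents that add atoms: none
Why: Kinetic deprotonation by the hindered lithium amide should occur at the unsubstituted α-methylene rather than at the methyl-bearing α-carbon, and the lithium enolate adds to the aldehyde (directed aldol addition); the new stereocenters are removed in step 2, so their configuration does not matter.

Step 2
Reactants: 3 tert-butyl 3-(1-hydroxyethyl)-5-methyl-4-oxopiperidine-1-carboxylate
Product: 5 tert-butyl (3E)-3-ethylidene-5-methyl-4-oxopiperidine-1-carboxylate, via secondary mesylate 4 (not isolated)
Conditions: MsCl (1.3 equiv), Et3N (3 equiv), CH2Cl2, 0 °C; then DBU (2 equiv), rt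
Reagents that add atoms: none
Why: Mesylation followed by E1cB elimination through the ketone enolate should give the conjugated exocyclic enone, the E isomer (methyl anti to the carbonyl) being the preferred geometry of 2-alkylidene cycloalkanones; the geometry is lost again in step 3.

Step 3
Reactants: 5 tert-butyl (3E)-3-ethylidene-5-methyl-4-oxopiperidine-1-carboxylate; 2 acetaldehyde
Product: 7 tert-butyl rac-(4S,7R,7aR)-4,7-dimethyl-6-oxo-1,3,4,6,7,7a-hexahydro-2H-cyclopenta[c]pyridine-2-carboxylate, via 1,4-diketone 6 (not isolated)
Conditions: 2 (5 equiv), 3-benzyl-5-(2-hydroxyethyl)-4-methylthiazolium chloride (0.2 equiv), Et3N (1 equiv), EtOH, 75 °C, sealed vessel; volatiles removed; then KOH (0.5 equiv), MeOH, 40 °C, stopped when 6 is consumed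
Reagents that add atoms: none
Why: The thiazol-2-ylidene formed from the thiazolium salt and Et3N adds to acetaldehyde to give a nucleophilic enaminol (acetyl anion equivalent) that adds to C7, the β-carbon of the s-cis-locked exocyclic enone (Stetter reaction), which forms C6–C7 and, after protonation at C7a, the 1,4-diketone 6; KOH then forms the methyl ketone enolate, whose carbon C5 attacks the ring ketone C4a, and E1cB dehydration of the ketol gives the conjugated cyclopentenone, which forms C5–C4a. The closest precedent is the thiazolium-catalysed addition of aliphatic aldehydes to enones followed by base cyclisation of the 2,5-diketone, as in the dihydrojasmone synthesis and in the closure of 2-(2-oxopropyl)cycloalkanones to bicyclic cyclopentenones. The five-membered ring closes in the 5-exo-trig mode (enolate carbon onto the carbonyl carbon), and this is the only productive aldol, because the other enolates of 6 can only give three-membered or bridged ketols that cannot dehydrate and revert. C7a and C4 are both α to the ring ketone in 6 and should settle as the cis-3,5-diequatorial piperidinone before closure, which puts the C4 methyl and C7 on the same face of the six-membered ring; C7 is α to the C6 ketone and should equilibrate to the methyl trans to C1, and it can be equilibrated again after step 4. The step needs cross-addition to win over acyloin self-condensation, which the reversibility of the acyloin pathway, the excess of aldehyde and the irreversible conjugate addition should secure, and it needs the double bond to stay at C4a=C5, which is secured by ending the base treatment before migration to C7=C7a sets in.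

Step 4
Reactants: 7 tert-butyl rac-(4S,7R,7aR)-4,7-dimethyl-6-oxo-1,3,4,6,7,7a-hexahydro-2H-cyclopenta[c]pyridine-2-carboxylate
Product: 8 tert-butyl rac-(4S,4aR,7R,7aS)-4,7-dimethyl-6-oxooctahydro-2H-cyclopenta[c]pyridine-2-carboxylate
Conditions: H2 (1 atm), 10% Pd/C, EtOAc, rt
Reagents that add atoms: none
Why: Heterogeneous hydrogenation of the enone should deliver hydrogen to the alkene face that carries H-7a and H-4 (the other face is screened by the axial hydrogens at C1 and C3 of the folded six-membered ring), as in the reduction of hydrindenones to cis-hydrindanones, which sets C4a with H-4a cis to H-7a and H-4, that is, the cis ring fusion with the C4 methyl cis to C5.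

Step 5
Reactants: 8 tert-butyl rac-(4S,4aR,7R,7aS)-4,7-dimethyl-6-oxooctahydro-2H-cyclopenta[c]pyridine-2-carboxylate
Product: 9 tert-butyl rac-(4S,4aR,6R,7R,7aS)-6-hydroxy-4,7-dimethyloctahydro-2H-cyclopenta[c]pyridine-2-carboxylate
Conditions: NaOMe (0.1 equiv), MeOH, rt; then NaBH4 (1.5 equiv), −20 °C
Reagents that add atoms: none
Why: After methoxide equilibration of the enolisable C7 to the exo methyl (trans to C1), hydride reduction with the small NaBH4 should occur from the convex face of the cis-fused bicycle, the face also preferred in 2-methylcyclopentanone, so that the C6 hydroxyl ends up on the concave face, trans to the C7 methyl.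

Step 6
Reactants: 9 tert-butyl rac-(4S,4aR,6R,7R,7aS)-6-hydroxy-4,7-dimethyloctahydro-2H-cyclopenta[c]pyridine-2-carboxylate
Product: 10 tert-butyl (4S,4aR,6R,7R,7aS)-6-acetoxy-4,7-dimethyloctahydro-2H-cyclopenta[c]pyridine-2-carboxylate
Conditions: immobilised Burkholderia cepacia lipase, vinyl acetate (5 equiv), MTBE, 35 °C, stopped near half conversion; chromatography
Reagents that add atoms: vinyl acetate CC(=O)OC=C
Why: Lipase-catalysed irreversible transesterification is a kinetic resolution of secondary alcohols, and the empirical size model for these enzymes predicts faster acylation of the enantiomer whose carbinol is R when the larger flank (the methyl-bearing C7 side) outranks the smaller one (C5H2), that is, the wanted 6R enantiomer, which is separated as its acetate from the unreacted mirror-image alcohol; this fixes the absolute configuration of all five stereocenters.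

Step 7
Reactants: 10 tert-butyl (4S,4aR,6R,7R,7aS)-6-acetoxy-4,7-dimethyloctahydro-2H-cyclopenta[c]pyridine-2-carboxylate
Product: 11 (4S,4aR,6R,7R,7aS)-2,4,7-trimethyloctahydro-1H-cyclopenta[c]pyridin-6-ol (6-epi-incarvilline)
Conditions: LiAlH4 (5 equiv), THF, reflux; aq NaOH work-up
Reagents that add atoms: none
Why: Hydride reduction with LiAlH4 should convert the tert-butyl carbamate into the N-methyl group and cleave the acetate in the same operation without touching any stereocenter.

Step 8
Reactants: 12 geranyl acetate
Product: 13 (2E,6E)-8-hydroxy-3,7-dimethylocta-2,6-dien-1-yl acetate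
Conditions: SeO2 (0.1 equiv), t-BuOOH (70% aq, 3 equiv), salicylic acid (0.1 equiv), CH2Cl2, rt
Reagents that add atoms: tert-butyl hydroperoxide CC(C)(C)OO
Why: Catalytic SeO2 allylic oxidation (ene reaction, then [2,3]-sigmatropic shift) should hydroxylate the E methyl group of the electron-rich terminal trisubstituted alkene with retention of the E geometry, while the alkene next to the acetate is deactivated.

Step 9
Reactants: 13 (2E,6E)-8-hydroxy-3,7-dimethylocta-2,6-dien-1-yl acetate
Product: 14 (2E,6E)-2,6-dimethylocta-2,6-diene-1,8-diol
Conditions: K2CO3 (0.2 equiv), MeOH, rt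
Reagents that add atoms: none
Why: Base-catalysed transesterification with methanol should remove the acetate without affecting the alkenes.

Step 10
Reactants: 14 (2E,6E)-2,6-dimethylocta-2,6-diene-1,8-diol
Product: 15 (2E,6E)-2,6-dimethylocta-2,6-dienedial
Conditions: activated MnO2 (20 equiv), CH2Cl2, rt
Reagents that add atoms: none
Why: MnO2 oxidation is selective for allylic alcohols and should give both enals without E/Z isomerisation.

Step 11
Reactants: 15 (2E,6E)-2,6-dimethylocta-2,6-dienedial
Product: 16 (2E,6E)-2,6-dimethylocta-2,6-dienedioic acid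
Conditions: NaClO2 (6 equiv), NaH2PO4 (6 equiv), 2-methyl-2-butene (20 equiv), t-BuOH–H2O, 0 °C to rt
Reagents that add atoms: sodium chlorite [Na+].[O-]Cl=O
Why: Pinnick oxidation should convert both α,β-unsaturated aldehydes into acids without isomerising the trisubstituted alkenes, the added alkene trapping the hypochlorous acid that is released.

Step 12
Reactants: 16 (2E,6E)-2,6-dimethylocta-2,6-dienedioic acid; 11 (4S,4aR,6R,7R,7aS)-2,4,7-trimethyloctahydro-1H-cyclopenta[c]pyridin-6-ol (2.2 equiv)
Product: 17 bis[(4S,4aR,6S,7R,7aS)-2,4,7-trimethyloctahydro-1H-cyclopenta[c]pyridin-6-yl] (2E,6E)-2,6-dimethylocta-2,6-dienedioate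
Conditions: PPh3 (3 equiv), DIAD (3 equiv), THF, 0 °C to rt
Reagents that add atoms: none
Why: In the Mitsunobu esterification each carboxylate should displace the oxyphosphonium of the secondary alcohol by SN2 with inversion, turning 6R into the 6S configuration of the target at both ends; esterification of amino alcohols of this ring type with unsaturated acids under these conditions is established.

**Compound list**

1 | tert-butyl 3-methyl-4-oxopiperidine-1-carboxylate (racemic) | CC1CN(C(=O)OC(C)(C)C)CCC1=O | starting material
2 | acetaldehyde | CC=O | starting material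
3 | tert-butyl 3-(1-hydroxyethyl)-5-methyl-4-oxopiperidine-1-carboxylate (mixture of racemic diastereomers) | CC(O)C1CN(C(=O)OC(C)(C)C)CC(C)C1=O | intermediate
4 | tert-butyl 3-methyl-5-[1-(methylsulfonyloxy)ethyl]-4-oxopiperidine-1-carboxylate (not isolated) | CC(OS(C)(=O)=O)C1CN(C(=O)OC(C)(C)C)CC(C)C1=O | intermediate
5 | tert-butyl (3E)-3-ethylidene-5-methyl-4-oxopiperidine-1-carboxylate (racemic) | C/C=C1\CN(C(=O)OC(C)(C)C)CC(C)C1=O | intermediate
6 | tert-butyl 3-methyl-4-oxo-5-(3-oxobutan-2-yl)piperidine-1-carboxylate (not isolated; racemic; 3,5-cis isomer drawn) | CC(=O)[C@H](C)[C@H]1CN(C(=O)OC(C)(C)C)C[C@@H](C)C1=O | intermediate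
7 | tert-butyl rac-(4S,7R,7aR)-4,7-dimethyl-6-oxo-1,3,4,6,7,7a-hexahydro-2H-cyclopenta[c]pyridine-2-carboxylate | O=C1C=C2[C@H](CN(C(=O)OC(C)(C)C)C[C@H]2C)[C@H]1C | intermediate
8 | tert-butyl rac-(4S,4aR,7R,7aS)-4,7-dimethyl-6-oxooctahydro-2H-cyclopenta[c]pyridine-2-carboxylate | O=C1C[C@H]2[C@H](CN(C(=O)OC(C)(C)C)C[C@H]2C)[C@H]1C | intermediate
9 | tert-butyl rac-(4S,4aR,6R,7R,7aS)-6-hydroxy-4,7-dimethyloctahydro-2H-cyclopenta[c]pyridine-2-carboxylate | O[C@@H]1C[C@H]2[C@H](CN(C(=O)OC(C)(C)C)C[C@H]2C)[C@H]1C | intermediate
10 | tert-butyl (4S,4aR,6R,7R,7aS)-6-acetoxy-4,7-dimethyloctahydro-2H-cyclopenta[c]pyridine-2-carboxylate | CC(=O)O[C@@H]1C[C@H]2[C@H](CN(C(=O)OC(C)(C)C)C[C@H]2C)[C@H]1C | intermediate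
11 | (4S,4aR,6R,7R,7aS)-2,4,7-trimethyloctahydro-1H-cyclopenta[c]pyridin-6-ol (6-epi-incarvilline) | O[C@@H]1C[C@H]2[C@H](CN(C)C[C@H]2C)[C@H]1C | intermediate
12 | geranyl acetate, (2E)-3,7-dimethylocta-2,6-dien-1-yl acetate | CC(C)=CCC/C(C)=C/COC(C)=O | starting material
13 | (2E,6E)-8-hydroxy-3,7-dimethylocta-2,6-dien-1-yl acetate | OC/C(C)=C/CC/C(C)=C/COC(C)=O | intermediate
14 | (2E,6E)-2,6-dimethylocta-2,6-diene-1,8-diol | OC/C(C)=C/CC/C(C)=C/CO | intermediate
15 | (2E,6E)-2,6-dimethylocta-2,6-dienedial | O=C/C(C)=C/CC/C(C)=C/C=O | intermediate
16 | (2E,6E)-2,6-dimethylocta-2,6-dienedioic acid | OC(=O)/C(C)=C/CC/C(C)=C/C(=O)O | intermediate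
17 | bis[(4S,4aR,6S,7R,7aS)-2,4,7-trimethyloctahydro-1H-cyclopenta[c]pyridin-6-yl] (2E,6E)-2,6-dimethylocta-2,6-dienedioate | C/C(=C\C(=O)O[C@H]1C[C@H]2[C@H](CN(C)C[C@H]2C)[C@H]1C)CC/C=C(\C)C(=O)O[C@H]1C[C@H]2[C@H](CN(C)C[C@H]2C)[C@H]1C | target

**Step count and risks**

Total step count: 12. Longest linear sequence: 8 steps (steps 1–7, then step 12); steps 8–11 form the second branch.

Steps most likely to fail:

Step 3. The acetyl anion equivalent may add too slowly to the β-methyl, α-branched enone, so that acyloin self-condensation of acetaldehyde and double-bond migration in 5 take over. The fallback replaces the carbene-derived acyl anion by a nitronate. It sets out from 5: DBU-mediated conjugate addition of nitroethane in MeCN should give tert-butyl 3-methyl-5-(3-nitrobutan-2-yl)-4-oxopiperidine-1-carboxylate F1. A Nef reaction (NaOMe, then aqueous TiCl3 buffered with NH4OAc) turns the nitro-bearing carbon into the C6 ketone and gives diketone 6, here isolated. KOH in MeOH then closes it to 7, where the route is rejoined.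

Step 6. The enzyme may discriminate the enantiomers of 9 poorly, or acylate the concave hydroxyl too slowly for a clean resolution. The fallback is a covalent resolution and sets out from 9: esterification with (2S)-2-methoxy-2-phenylacetic acid (DCC, DMAP, CH2Cl2) gives two diastereomeric esters that are separated by crystallisation or chromatography. The ester of the wanted enantiomer, tert-butyl (4S,4aR,6R,7R,7aS)-6-{[(2S)-2-methoxy-2-phenylacetyl]oxy}-4,7-dimethyloctahydro-2H-cyclopenta[c]pyridine-2-carboxylate F2, is reduced with LiAlH4 in refluxing THF, which cleaves the ester and converts Boc into N-methyl. The fallback comes back to the route at 11.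

Step 12. Elimination of the activated concave alcohol to a cyclopentene, or incomplete double displacement by the weakly acidic dienedioic acid, may erode the double inversion. The fallback separates inversion from ester formation and sets out from 11: a single Mitsunobu reaction with the more acidic 4-nitrobenzoic acid (PPh3, DIAD, toluene) should give (4S,4aR,6S,7R,7aS)-2,4,7-trimethyloctahydro-1H-cyclopenta[c]pyridin-6-yl 4-nitrobenzoate F3. Methanolysis (K2CO3, MeOH) gives (4S,4aR,6S,7R,7aS)-2,4,7-trimethyloctahydro-1H-cyclopenta[c]pyridin-6-ol (incarvilline) F4. Yamaguchi esterification of 16 with F4 (2,4,6-trichlorobenzoyl chloride, Et3N, then F4 and DMAP, toluene), with retention at C6, comes back to the route at 17.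

Further compounds
F1 | step 3 | tert-butyl 3-methyl-5-(3-nitrobutan-2-yl)-4-oxopiperidine-1-carboxylate (mixture of diastereomers) | CC(C(C)[N+](=O)[O-])C1CN(C(=O)OC(C)(C)C)CC(C)C1=O
F2 | step 6 | tert-butyl (4S,4aR,6R,7R,7aS)-6-{[(2S)-2-methoxy-2-phenylacetyl]oxy}-4,7-dimethyloctahydro-2H-cyclopenta[c]pyridine-2-carboxylate | CO[C@H](C(=O)O[C@@H]1C[C@H]2[C@H](CN(C(=O)OC(C)(C)C)C[C@H]2C)[C@H]1C)c1ccccc1
F3 | step 12 | (4S,4aR,6S,7R,7aS)-2,4,7-trimethyloctahydro-1H-cyclopenta[c]pyridin-6-yl 4-nitrobenzoate | O=C(O[C@H]1C[C@H]2[C@H](CN(C)C[C@H]2C)[C@H]1C)c1ccc(cc1)[N+](=O)[O-]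
F4 | step 12 | (4S,4aR,6S,7R,7aS)-2,4,7-trimethyloctahydro-1H-cyclopenta[c]pyridin-6-ol (incarvilline) | O[C@H]1C[C@H]2[C@H](CN(C)C[C@H]2C)[C@H]1C
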